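The delay number 0.109 carries this flask. The delay number is the late onward constant of open intermediate times the mean waiting of a dosed reagent, so it says how much open intermediate a later start spares.

| flask | starting material | fresh partner | coupling partner | protic impurity | remark | time |
|---|---|---|---|---|---|---|
| cedar | 0.055 M | 0.95 equiv | 2.5 equiv | 5.5 mM | run made earlier |  |
| alder | 0.055 M | 0.95 equiv | 2.5 equiv | 7.7 mM | run made earlier |  |
| larch | 0.055 M | 0.95 equiv | 2.5 equiv | 12 mM | run made earlier |  |
| Thursday's | 0.055 M | 0.950 equiv | 2.50 equiv | 5.50 mM | everything together in a closed stirred flask, run for 3.0 h | 3.0 h |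
| Saturday's | 0.055 M | 0.950 equiv | 2.50 equiv | 5.50 mM | one stirred flow tank at steady state, fed with the mixture as stated, mean residence time 3.0 h |  |
| Wednesday's | 0.055 M (fed, over 1.50 h) | 0.950 equiv | 2.50 equiv | 5.50 mM | a stirred flask in which starting material is dosed at a steady rate over 1.50 h without added volume, worked up at 3.0 h | 3.0 h |
| Friday's | 0.055 M | 0.950 equiv | 2.50 equiv (fed, over 1.50 h) | 5.50 mM | a stirred flask in which coupling partner is dosed at a steady rate over 1.50 h without added volume, worked up at 3.0 h | 3.0 h |

- cedar (time / min: open intermediate / %, target / %): 20.0: 43.1, 0; 40.0: 59.9, 1.4; 60.0: 66.5, 5.0; 80.0: 68.6, 7.0; 120: 66.2, 12.9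
- alder (time / h: open intermediate / %, target / %): 0.667: 57.5, 1.9; 1.33: 66.4, 6.2; 2.00: 63.3, 12.4; 3.00: 55.0, 21.7; 4.00: 47.2, 28.5
- larch (time / h: open intermediate / %, target / %): 0.667: 53.7, 0.9; 1.33: 60.1, 5.2; 2.00: 57.9, 12.1; 3.00: 49.3, 20.8; 4.00: 42.1, 28.6

(standard deviation of a reading: 0.5 percentage points)

- the stated concentrations are those of everything mixed, before any reaction; amounts are the same in each set-up
- the feed brings no volume worth counting
- the earlier runs were made in a closed, stirred flask

1. the set-up with the highest amount of open intermediate at the outlet or at the end, in percent of the starting material put in ("none" if the first two lie within 2 percentage points) (Thursday's / Saturday's / Wednesday's / Friday's / none)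
2. amount of open intermediate at the outlet or at the end, in percent of the starting material put in, Thursday's
3. amount of open intermediate at the outlet or at the end, in percent of the starting material put in, Saturday's
4. amount of open intermediate at the outlet or at the end, in percent of the starting material put in, Wednesday's
5. amount of open intermediate at the outlet or at the end, in percent of the starting material put in, Friday's

In the alder run, target rises from 12.4 % to 28.5 % between 2.00 h and 4.00 h. That reads as a pseudo-first-order onward constant of 0.146 /h. The cedar run, with Thursday's charge, holds 66.2 % open intermediate at 120 min, so my own reckoning decays this to 57.2 % at 3.0 h.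

A steady feed over 1.50 h arrives on average after 0.750 h. If coupling partner starts the chain, Friday's is Thursday's on a later clock, a factor of 1.12. Averaging over the whole feed gives 64.0 %, and using the mean instead errs by 0.13 percentage points.

One number is not enough, though. Target reads 0 % at 20.0 min in the cedar run, so the onward step ripens. The ripening starts with Wednesday's dose, so early open intermediate there meets a smaller constant. As a plain assumption, my reckoning still applies the late constant to Wednesday's open intermediate from the mean arrival of starting material onward. From the cedar sum of 79.1 %, that leaves 57.0 %. My reckoning therefore puts Friday's first, higher than Wednesday's by 7 points.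

The forecast gives 57.5 %, 48 %, 62 % and 61 %, with best none, and adds: “This is a rough estimate, since the lag's mechanism is uncertain.”

The flask gives 57.7 %, 48.6 %, 58.3 % and 64.4 % in that order, with best Friday's.

    open intermediate + second intermediate → target (k = 0.105 /M/min)
    starting material + coupling partner → open intermediate (k = 0.276 /M/min)
    starting material + protic impurity → quenched substrate (k = 14.9 /M/min)
    coupling partner + fresh partner → second intermediate (k = 0.0861 /M/min)
    2 open intermediate → homo product (k = 0.0108 /M/min)

Friday's over Thursday's is 1.12, beside the 1.12 from the delay number. Wednesday's over Thursday's is 1.01, so that flask does not show the factor. Friday's ends with 15.0 % target against Thursday's 22.2 %, and with the making of target struck out, Friday's holds 78.1 % open intermediate.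

The runs are calculated for an exercise, and the scatter is random.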